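The readings are calculated with constants of no real substance; the scatter is artificial.

Subtract the runs.

| setting | Sunday's | Saturday's | flask |
|---|---|---|---|
| E | 0.50 M | 0.75 M | 1.0 M |
| D | 0.10 M | 0.10 M | 0.100 M |
| remark | run made earlier | run made earlier |  |
| time |  |  | 12 min |

| run | time / min | G / % | J / % | L / % |
|---|---|---|---|---|
| Sunday's | 1.00 | 2.4 | 10.3 | 28.4 |
| Sunday's | 2.00 | 5.3 | 11.6 | 37.8 |
| Sunday's | 2.50 | 8.4 | 11.9 | 40.5 |
| Sunday's | 4.00 | 14.5 | 9.9 | 47.9 |
| Sunday's | 6.00 | 22.0 | 7.3 | 53.0 |
| Sunday's | 10.0 | 28.7 | 4.0 | 59.5 |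
| Sunday's | 15.0 | 33.9 | 1.6 | 62.5 |
| Saturday's | 0.833 | 2.0 | 9.8 | 23.5 |
| Saturday's | 2.00 | 6.8 | 12.2 | 36.1 |
| Saturday's | 4.00 | 14.5 | 10.5 | 45.9 |
| Saturday's | 6.00 | 22.0 | 7.6 | 51.6 |
| Saturday's | 8.00 | 26.0 | 6.3 | 55.8 |
| Saturday's | 12.0 | 32.3 | 2.6 | 59.5 |
| Saturday's | 15.0 | 34.1 | 1.6 | 61.3 |

(scatter of a reading: 0.5 percentage points)

1. concentration of G at 12 min, in M
2. concentration of J at 12 min, in M
3. concentration of L at 12 min, in M

Sunday's and Saturday's runs charge the same D and differ in E, so the difference between their L concentrations belongs to the extra E. At 6.00 min the G columns stand level, 22.0 % and 22.0 %, which is how a product behaves when its concentration grows in proportion to the charge. The L column sinks instead: 62.5 % against 61.3 % at 15.0 min. Turned into concentrations, these readings are 0.375 M and 0.521 M.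

Call the extra L gained per unit of extra E, with D and time held, the marginal yield of L, a selectivity for L of the added E. Read from these two rows, it is 0.584. That is less than Saturday's share of L, so on this reading the added E pulls the percentage of L down.

Saturday's row at 12.0 min gives 0.506 M of L. Adding the marginal yield for the flask's extra 0.250 M of E gives 0.652 M. Each percentage carries 0.5 percentage points, so this yield is a reading, and one taken at 15.0 min, later than the asked time.

The forecast gives G 0.35 M, J 0.033 M and L 0.64 M, on the ground that “Each product therefore seems to scale with the total charge”. Its L is a little less than the reckoning here.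

The flask gives G 0.365 M, J 0.0295 M and L 0.647 M, and the forecast stands within its margins. In this flask at 12.0 min, Z still holds 2.99 % of the charge. The step from Saturday's row to the flask yields 0.566 of L per unit of E, beside the 0.584 read earlier.

    E ⇌ D (K = 0.150, k = 0.00890 s⁻¹)
    E → J (k = 0.00390 s⁻¹)
    D → L (k = 0.110 s⁻¹)
    D ⇌ Q (K = 9.30, k = 6.20 × 10⁻⁴ s⁻¹)
    Q → X (k = 0.0450 s⁻¹)
    E ⇌ Z (K = 1.00, k = 0.00950 s⁻¹)
    J → G (k = 0.00600 s⁻¹)

For the neighbour with 2.5 M of E, the marginal yield added to this flask's L gives 1.52 M. The computed value is 1.49 M, somewhat lower.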